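**Retrosynthetic overview**
1. Target 25 ⇐ epoxide 24 by invertive bromide opening; 24 ⇐ prenyl ketol 23 (Shi epoxidation) ⇐ allyl ketol 22 (cross-metathesis).
2. Quaternary carbinol ⇐ hydroxyl-directed allylboration of the lactate-derived α-hydroxy ketone 18; the lactate carbinol is then oxidised to the acetyl C=O (traceless stereo-relay).
3. Ring C1–H ⇐ kinetic ketonisation of an exocyclic enol released by Pd-catalysed decarboxylation of 14.
4. Key disconnection: the cyclohexane is closed by double C-alkylation of β-keto ester 12 with the acyclic bis-electrophile 8, which already carries the trans Br/Cl pair.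
5. That pair comes from catalytic enantioselective bromochlorination of the (Z)-allylic alcohol 6, not from halogenating a preformed cyclohexene; the single ring is formed in step 7.

Assumption: 1, 9, 10 and all stated reagents are purchasable, and in step 4 the enantiomer of the chiral Schiff-base ligand that gives (2S,3S)-7 is used (its antipode gives the mirror image).

**Step 1**
Reactants: 1 4-bromobut-1-yne
Product: 3 methyl 5-bromopent-2-ynoate, via lithium acetylide 2 (not isolated)
Conditions: n-BuLi (1.05 equiv), THF, −78 °C; then ClCO2Me, −78 → −30 °C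
Reagents that add atoms: methyl chloroformate COC(=O)Cl
Why: Deprotonation of the terminal alkyne and C-acylation of the lithium acetylide with a chloroformate are much faster at −78 °C than any attack on the primary bromide, and no stereocentre is involved.

**Step 2**
Reactants: 3 methyl 5-bromopent-2-ynoate
Product: 5 methyl (2Z)-5-bromo-3-methylpent-2-enoate, via alkenylcuprate 4 (not isolated)
Conditions: Me2CuLi (from MeLi and CuI, 1.2 equiv), THF, −78 °C, 30 min; aq. NH4Cl quench at −78 °C
Reagents that add atoms: lithium dimethylcuprate [Li+].C[Cu-]C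
Why: Syn-carbocupration (conjugate addition) of the ynoate followed by cold protonation with retention puts the new methyl and H cis, so the CH2CH2Br chain ends cis to the ester (Z), while the low temperature prevents allenoate equilibration and substitution of the primary bromide.

**Step 3**
Reactants: 5 methyl (2Z)-5-bromo-3-methylpent-2-enoate
Product: 6 (2Z)-5-bromo-3-methylpent-2-en-1-ol
Conditions: i-Bu2AlH (2.3 equiv), CH2Cl2, −78 °C; potassium sodium tartrate work-up
Reagents that add atoms: none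
Why: Hydride 1,2-reduction of the enoate to the allylic alcohol keeps the Z geometry and leaves the alkyl bromide untouched at −78 °C.

**Step 4**
Reactants: 6 (2Z)-5-bromo-3-methylpent-2-en-1-ol
Product: 7 (2S,3S)-2,5-dibromo-3-chloro-3-methylpentan-1-ol
Conditions: NBS (1.1 equiv), ClTi(OiPr)3 (1.1 equiv), chiral tridentate salicylaldimine–amino alcohol Schiff-base ligand (20 mol%), hexanes, −20 °C
Reagents that add atoms: N-bromosuccinimide O=C1CCC(=O)N1Br; chlorotitanium triisopropoxide CC(C)O[Ti](Cl)(OC(C)C)OC(C)C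
Why: Burns-type catalytic enantioselective bromochlorination of the allylic alkoxide bound to tetravalent titanium puts Br at the proximal carbon and Cl at the distal tertiary carbon, where the Markovnikov and catalyst preferences coincide; anti addition across the Z alkene fixes the (2S*,3S*) relative configuration (the future trans ring Br/Cl) and the ligand fixes the absolute sense.

**Step 5**
Reactants: 7 (2S,3S)-2,5-dibromo-3-chloro-3-methylpentan-1-ol
Product: 8 (2S,3S)-2,5-dibromo-3-chloro-3-methylpentyl trifluoromethanesulfonate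
Conditions: Tf2O (1.2 equiv), 2,6-lutidine (1.5 equiv), CH2Cl2, −78 °C, 20 min; cold pentane/silica filtration, used at once
Reagents that add atoms: triflic anhydride O=S(=O)(OS(=O)(=O)C(F)(F)F)C(F)(F)F
Why: O-Sulfonylation of the primary alcohol under cold, weakly basic conditions gives the only leaving group reactive enough for substitution next to the CHBr carbon without touching either stereocentre.

**Step 6**
Reactants: 9 ethyl (2S)-2-[(tert-butyldimethylsilyl)oxy]propanoate; 10 prop-2-en-1-yl acetate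
Product: 12 prop-2-en-1-yl (4S)-4-[(tert-butyldimethylsilyl)oxy]-3-oxopentanoate, via lithium enolate 11 (not isolated)
Conditions: LiN(i-Pr)2 (2.1 equiv), 10 (2.1 equiv), THF, −78 °C; then 9, −78 °C, 1 h; AcOH quench
Reagents that add atoms: none
Why: Crossed Claisen condensation of the acetate enolate with the α-silyloxy ester is faster at −78 °C than α-deprotonation of 9, so the lactate stereocentre is carried through unchanged (the second equivalent of enolate absorbs the acidic product proton).

**Step 7**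
Reactants: 12 prop-2-en-1-yl (4S)-4-[(tert-butyldimethylsilyl)oxy]-3-oxopentanoate; 8 (2S,3S)-2,5-dibromo-3-chloro-3-methylpentyl trifluoromethanesulfonate
Product: 14 prop-2-en-1-yl (3S,4S)-3-bromo-1-[(2S)-2-[(tert-butyldimethylsilyl)oxy]propanoyl]-4-chloro-4-methylcyclohexane-1-carboxylate (C1 epimers), via bromo keto ester 13 (not isolated)
Conditions: NaH (2.2 equiv), THF, 0 °C; 8 added at −20 → 0 °C; then rt → 40 °C (0.05 M)
Reagents that add atoms: none
Why: Double C-alkylation of the β-keto ester (sodium enolate in THF favours C- over O-attack) proceeds by intermolecular substitution of the triflate and then 6-exo-tet closure onto the primary bromide, for which O-closure would need an eight-membered ring; the quaternary C1 formed here is erased in step 8 and the Br/Cl centres are not touched.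

**Step 8**
Reactants: 14 prop-2-en-1-yl (3S,4S)-3-bromo-1-[(2S)-2-[(tert-butyldimethylsilyl)oxy]propanoyl]-4-chloro-4-methylcyclohexane-1-carboxylate
Product: 17 (2S)-1-[(1S,3S,4S)-3-bromo-4-chloro-4-methylcyclohexyl]-2-[(tert-butyldimethylsilyl)oxy]propan-1-one, via keto acid 15 (not isolated), via enol 16 (not isolated)
Conditions: Pd(OAc)2 (5 mol%), PPh3 (20 mol%), HCO2H (3 equiv), Et3N (3.5 equiv), THF, 0 °C → rt
Reagents that add atoms: none
Why: Tsuji-type deallylation by zerovalent palladium with formate as hydride donor, then decarboxylation, gives the exocyclic enol, whose kinetic ketonisation (Zimmerman-type protonation) occurs on the equatorial face because the axial face is blocked by the syn-axial C3–Br of the preferred chair (Br/Cl diaxial, methyl equatorial); this places H trans and the acyl group cis to Br, i.e. (1S), under non-basic conditions that preserve this less stable epimer and the lactate centre.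

**Step 9**
Reactants: 17 (2S)-1-[(1S,3S,4S)-3-bromo-4-chloro-4-methylcyclohexyl]-2-[(tert-butyldimethylsilyl)oxy]propan-1-one
Product: 18 (2S)-1-[(1S,3S,4S)-3-bromo-4-chloro-4-methylcyclohexyl]-2-hydroxypropan-1-one
Conditions: HF·pyridine, pyridine/THF, 0 °C → rt
Reagents that add atoms: none
Why: Fluoride-mediated desilylation under buffered acidic conditions frees the α-hydroxyl without enolising either α-centre of the ketone.

**Step 10**
Reactants: 18 (2S)-1-[(1S,3S,4S)-3-bromo-4-chloro-4-methylcyclohexyl]-2-hydroxypropan-1-one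
Product: 21 (2S,3R)-3-[(1S,3S,4S)-3-bromo-4-chloro-4-methylcyclohexyl]hex-5-ene-2,3-diol, via mixed boronate 19 (not isolated), via cyclic borate 20 (not isolated)
Conditions: CH2=CHCH2B(OiPr)2 (1.5 equiv), CH2Cl2, 0 °C → rt; then pH 7 aqueous work-up
Reagents that add atoms: diisopropyl prop-2-en-1-ylboronate C=CCB(OC(C)C)OC(C)C
Why: Hydroxyl-directed allylboration: alkoxy exchange tethers boron to the α-oxygen, boron then chelates the ketone, and the allyl group is delivered through a chair six-membered (Zimmerman–Traxler) transition state on the face anti to the C-methyl of the five-membered chelate (Cram-chelate sense); this sets the (R) quaternary carbinol, and the ring carbon C1, flanked by two CH2 groups, exerts no competing bias.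

**Step 11**
Reactants: 21 (2S,3R)-3-[(1S,3S,4S)-3-bromo-4-chloro-4-methylcyclohexyl]hex-5-ene-2,3-diol
Product: 22 (3R)-3-[(1S,3S,4S)-3-bromo-4-chloro-4-methylcyclohexyl]-3-hydroxyhex-5-en-2-one
Conditions: Dess–Martin periodinane (1.3 equiv), CH2Cl2, 0 °C → rt
Reagents that add atoms: none
Why: Dess–Martin oxidation converts the secondary alcohol into the acetyl ketone and cannot touch the tertiary carbinol, so the relay stereocentre is removed and the quaternary centre is kept.

**Step 12**
Reactants: 22 (3R)-3-[(1S,3S,4S)-3-bromo-4-chloro-4-methylcyclohexyl]-3-hydroxyhex-5-en-2-one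
Product: 23 (3R)-3-[(1S,3S,4S)-3-bromo-4-chloro-4-methylcyclohexyl]-3-hydroxy-6-methylhept-5-en-2-one
Conditions: second-generation Grubbs catalyst RuCl2(=CHPh)(H2IMes)(PCy3) (5 mol%), 2-methylbut-2-ene (large excess), CH2Cl2, 40 °C
Reagents that add atoms: 2-methylbut-2-ene CC=C(C)C
Why: Olefin cross-metathesis of the terminal alkene with excess 2-methylbut-2-ene converts allyl into prenyl with loss of propene; alkyl halides and the ketol are inert and no stereocentre is involved.

**Step 13**
Reactants: 23 (3R)-3-[(1S,3S,4S)-3-bromo-4-chloro-4-methylcyclohexyl]-3-hydroxy-6-methylhept-5-en-2-one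
Product: 24 (3R)-3-[(1S,3S,4S)-3-bromo-4-chloro-4-methylcyclohexyl]-4-[(2S)-3,3-dimethyloxiran-2-yl]-3-hydroxybutan-2-one
Conditions: L-fructose-derived Shi ketone (30 mol%), KHSO5 (as 2KHSO5·KHSO4·K2SO4), K2CO3, Bu4NHSO4 (cat.), MeCN/CH2(OMe)2/aq. Na2B4O7 buffer, 0 °C
Reagents that add atoms: potassium peroxymonosulfate [K+].[O-]S(=O)(=O)OO
Why: Shi asymmetric epoxidation of the only alkene, a trisubstituted one, by the chiral dioxirane through the spiro transition state is reagent-controlled, and the L-fructose-derived ketone gives the (S)-epoxide.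

**Step 14**
Reactants: 24 (3R)-3-[(1S,3S,4S)-3-bromo-4-chloro-4-methylcyclohexyl]-4-[(2S)-3,3-dimethyloxiran-2-yl]-3-hydroxybutan-2-one
Product: 25 (3R,5R)-5-bromo-3-[(1S,3S,4S)-3-bromo-4-chloro-4-methylcyclohexyl]-3,6-dihydroxy-6-methylheptan-2-one
Conditions: Li2NiBr4 (2 equiv, 0.4 M in THF), THF, 0 °C → rt; pH 7 phosphate work-up
Reagents that add atoms: dilithium tetrabromonickelate [Li+].[Li+].Br[Ni-2](Br)(Br)Br
Why: Soft bromide from the divalent nickel ate complex opens the trisubstituted epoxide by SN2 at the less substituted carbon with inversion, giving the (5R) bromide and the tertiary alcohol; the near-neutral medium avoids attack by the tertiary hydroxyl and leaves the ring halides alone.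

**Compound list**
1 | 4-bromobut-1-yne | C#CCCBr | starting material
2 | lithium 4-bromobut-1-yn-1-ide | [Li]C#CCCBr | intermediate
3 | methyl 5-bromopent-2-ynoate | COC(=O)C#CCCBr | intermediate
4 | lithium [(1E)-4-bromo-1-(methoxycarbonyl)-2-methylbut-1-en-1-yl](methyl)cuprate | [Li+].COC(=O)/C([Cu-]C)=C(/C)CCBr | intermediate
5 | methyl (2Z)-5-bromo-3-methylpent-2-enoate | COC(=O)/C=C(/C)CCBr | intermediate
6 | (2Z)-5-bromo-3-methylpent-2-en-1-ol | OC/C=C(/C)CCBr | intermediate
7 | (2S,3S)-2,5-dibromo-3-chloro-3-methylpentan-1-ol | BrCC[C@](C)(Cl)[C@@H](Br)CO | intermediate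
8 | (2S,3S)-2,5-dibromo-3-chloro-3-methylpentyl trifluoromethanesulfonate | BrCC[C@](C)(Cl)[C@@H](Br)COS(=O)(=O)C(F)(F)F | intermediate
9 | ethyl (2S)-2-[(tert-butyldimethylsilyl)oxy]propanoate | C[C@H](O[Si](C)(C)C(C)(C)C)C(=O)OCC | starting material
10 | prop-2-en-1-yl acetate | CC(=O)OCC=C | starting material
11 | lithium 1-(prop-2-en-1-yloxy)ethen-1-olate | [Li]OC(=C)OCC=C | intermediate
12 | prop-2-en-1-yl (4S)-4-[(tert-butyldimethylsilyl)oxy]-3-oxopentanoate | C[C@H](O[Si](C)(C)C(C)(C)C)C(=O)CC(=O)OCC=C | intermediate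
13 | prop-2-en-1-yl (4S)-2-[(2S,3S)-2,5-dibromo-3-chloro-3-methylpentyl]-4-[(tert-butyldimethylsilyl)oxy]-3-oxopentanoate (C2 epimers) | BrCC[C@](C)(Cl)[C@@H](Br)CC(C(=O)OCC=C)C(=O)[C@H](C)O[Si](C)(C)C(C)(C)C | intermediate
14 | prop-2-en-1-yl (3S,4S)-3-bromo-1-[(2S)-2-[(tert-butyldimethylsilyl)oxy]propanoyl]-4-chloro-4-methylcyclohexane-1-carboxylate (C1 epimers) | C=CCOC(=O)C1(C(=O)[C@H](C)O[Si](C)(C)C(C)(C)C)CC[C@](C)(Cl)[C@@H](Br)C1 | intermediate
15 | (3S,4S)-3-bromo-1-[(2S)-2-[(tert-butyldimethylsilyl)oxy]propanoyl]-4-chloro-4-methylcyclohexane-1-carboxylic acid | OC(=O)C1(C(=O)[C@H](C)O[Si](C)(C)C(C)(C)C)CC[C@](C)(Cl)[C@@H](Br)C1 | intermediate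
16 | (2S)-1-[(3S,4S)-3-bromo-4-chloro-4-methylcyclohexylidene]-2-[(tert-butyldimethylsilyl)oxy]propan-1-ol | C[C@H](O[Si](C)(C)C(C)(C)C)C(O)=C1CC[C@](C)(Cl)[C@@H](Br)C1 | intermediate
17 | (2S)-1-[(1S,3S,4S)-3-bromo-4-chloro-4-methylcyclohexyl]-2-[(tert-butyldimethylsilyl)oxy]propan-1-one | C[C@H](O[Si](C)(C)C(C)(C)C)C(=O)[C@H]1CC[C@](C)(Cl)[C@@H](Br)C1 | intermediate
18 | (2S)-1-[(1S,3S,4S)-3-bromo-4-chloro-4-methylcyclohexyl]-2-hydroxypropan-1-one | C[C@H](O)C(=O)[C@H]1CC[C@](C)(Cl)[C@@H](Br)C1 | intermediate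
19 | (2S)-1-[(1S,3S,4S)-3-bromo-4-chloro-4-methylcyclohexyl]-1-oxopropan-2-yl propan-2-yl prop-2-en-1-ylboronate | C[C@H](OB(CC=C)OC(C)C)C(=O)[C@H]1CC[C@](C)(Cl)[C@@H](Br)C1 | intermediate
20 | (4R,5S)-4-[(1S,3S,4S)-3-bromo-4-chloro-4-methylcyclohexyl]-5-methyl-2-(propan-2-yloxy)-4-(prop-2-en-1-yl)-1,3,2-dioxaborolane | C[C@@H]1OB(OC(C)C)O[C@]1(CC=C)[C@H]2CC[C@](C)(Cl)[C@@H](Br)C2 | intermediate
21 | (2S,3R)-3-[(1S,3S,4S)-3-bromo-4-chloro-4-methylcyclohexyl]hex-5-ene-2,3-diol | C[C@H](O)[C@@](O)(CC=C)[C@H]1CC[C@](C)(Cl)[C@@H](Br)C1 | intermediate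
22 | (3R)-3-[(1S,3S,4S)-3-bromo-4-chloro-4-methylcyclohexyl]-3-hydroxyhex-5-en-2-one | CC(=O)[C@@](O)(CC=C)[C@H]1CC[C@](C)(Cl)[C@@H](Br)C1 | intermediate
23 | (3R)-3-[(1S,3S,4S)-3-bromo-4-chloro-4-methylcyclohexyl]-3-hydroxy-6-methylhept-5-en-2-one | CC(=O)[C@@](O)(CC=C(C)C)[C@H]1CC[C@](C)(Cl)[C@@H](Br)C1 | intermediate
24 | (3R)-3-[(1S,3S,4S)-3-bromo-4-chloro-4-methylcyclohexyl]-4-[(2S)-3,3-dimethyloxiran-2-yl]-3-hydroxybutan-2-one | CC(=O)[C@@](O)(C[C@@H]1OC1(C)C)[C@H]2CC[C@](C)(Cl)[C@@H](Br)C2 | intermediate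
25 | (3R,5R)-5-bromo-3-[(1S,3S,4S)-3-bromo-4-chloro-4-methylcyclohexyl]-3,6-dihydroxy-6-methylheptan-2-one | CC(=O)[C@@](O)(C[C@@H](Br)C(C)(C)O)[C@H]1CC[C@](C)(Cl)[C@@H](Br)C1 | target

**Step count**
Total: 14 steps. Longest linear sequence: 13 steps (steps 1–5, then 7–14); step 6 is a one-step side branch.

**Three steps most likely to fail**

Step 8 (C1 configuration). The wanted (1S) ketone, with acyl cis to Br, is the less stable epimer, and the ketonisation may be less face-selective than argued. The fallback replaces in-situ ketonisation by protonation of a regiodefined enolate. It sets out from 14: deallylation with Pd(PPh3)4 and morpholine at 0 °C gives acid 15, which is now isolated cold. N,O-bis(trimethylsilyl)acetamide converts it into trimethylsilyl (3S,4S)-3-bromo-1-[(2S)-2-[(tert-butyldimethylsilyl)oxy]propanoyl]-4-chloro-4-methylcyclohexane-1-carboxylate F8. Warming F8 in toluene (60–80 °C) causes silyl-transfer decarboxylation to the C1 silyl enol ether tert-butyl({(2S)-1-[(3S,4S)-3-bromo-4-chloro-4-methylcyclohexylidene]-1-[(trimethylsilyl)oxy]propan-2-yl}oxy)dimethylsilane F9. Anhydrous fluoride (Bu4N+ Ph3SiF2−) at −78 °C liberates the enolate at C1 only, and a bulky proton donor (2,6-di-tert-butylphenol) protonates it from the unshielded equatorial face. The route is rejoined at 17.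

Step 7 (annulation). Intermolecular substitution at a primary triflate next to CHBr may lose to E2 (giving a 2-bromoallyl unit) or to O-alkylation. The fallback makes the hindered displacement intramolecular. It sets out from 7 and 12. Alcohol 7 is silylated (TBSOTf, 2,6-lutidine) to tert-butyl{[(2S,3S)-2,5-dibromo-3-chloro-3-methylpentyl]oxy}dimethylsilane F4. Its unhindered primary bromide alkylates 12 (Cs2CO3, DMF, 40 °C) to give prop-2-en-1-yl (4S)-2-[(3S,4S)-4-bromo-3-chloro-3-methyl-5-[(tert-butyldimethylsilyl)oxy]pentyl]-4-[(tert-butyldimethylsilyl)oxy]-3-oxopentanoate F5. The primary silyl ether is cleaved selectively (pyridinium p-toluenesulfonate, MeOH) to prop-2-en-1-yl (4S)-2-[(3S,4S)-4-bromo-3-chloro-5-hydroxy-3-methylpentyl]-4-[(tert-butyldimethylsilyl)oxy]-3-oxopentanoate F6. MsCl/Et3N gives prop-2-en-1-yl (4S)-2-[(3S,4S)-4-bromo-3-chloro-5-[(methanesulfonyl)oxy]-3-methylpentyl]-4-[(tert-butyldimethylsilyl)oxy]-3-oxopentanoate F7. Cs2CO3 in DMF at 45 °C then closes the ring by 6-exo-tet C-alkylation, returning to 14.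

Step 4 (bromochlorination). The ee and regioselectivity on this (Z)-trisubstituted, bromide-bearing substrate are not precedented exactly. The fallback puts the halogens on a preformed ring in which C1 is quaternary. It sets out from 12: Knoevenagel condensation with paraformaldehyde (cat. piperidinium acetate) in the presence of excess isoprene generates prop-2-en-1-yl (4S)-4-[(tert-butyldimethylsilyl)oxy]-2-methylidene-3-oxopentanoate F1. F1 is trapped in situ by a para-selective Diels–Alder reaction to give prop-2-en-1-yl 1-[(2S)-2-[(tert-butyldimethylsilyl)oxy]propanoyl]-4-methylcyclohex-3-ene-1-carboxylate F2. Because C1 of F2 carries two acyl groups of similar size, both chairs are accessible and each bromonium face can be opened trans-diaxially at the tertiary carbon. Bu4N+ BrCl2− in CH2Cl2 at 0 °C should therefore give only Markovnikov anti adducts: 14 and its ring diastereomer prop-2-en-1-yl (3R,4R)-3-bromo-1-[(2S)-2-[(tert-butyldimethylsilyl)oxy]propanoyl]-4-chloro-4-methylcyclohexane-1-carboxylate F3, in about 1:1 ratio. These are separated by chromatography using the fixed (S)-silyloxy centre, and the route is rejoined at 14 at the cost of half the material.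

**Further compounds**
F1 | step 4 | prop-2-en-1-yl (4S)-4-[(tert-butyldimethylsilyl)oxy]-2-methylidene-3-oxopentanoate | C=C(C(=O)OCC=C)C(=O)[C@H](C)O[Si](C)(C)C(C)(C)C
F2 | step 4 | prop-2-en-1-yl 1-[(2S)-2-[(tert-butyldimethylsilyl)oxy]propanoyl]-4-methylcyclohex-3-ene-1-carboxylate (C1 epimers) | C=CCOC(=O)C1(C(=O)[C@H](C)O[Si](C)(C)C(C)(C)C)CCC(C)=CC1
F3 | step 4 | prop-2-en-1-yl (3R,4R)-3-bromo-1-[(2S)-2-[(tert-butyldimethylsilyl)oxy]propanoyl]-4-chloro-4-methylcyclohexane-1-carboxylate (C1 epimers) | C=CCOC(=O)C1(C(=O)[C@H](C)O[Si](C)(C)C(C)(C)C)CC[C@@](C)(Cl)[C@H](Br)C1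
F4 | step 7 | tert-butyl{[(2S,3S)-2,5-dibromo-3-chloro-3-methylpentyl]oxy}dimethylsilane | BrCC[C@](C)(Cl)[C@@H](Br)CO[Si](C)(C)C(C)(C)C
F5 | step 7 | prop-2-en-1-yl (4S)-2-[(3S,4S)-4-bromo-3-chloro-3-methyl-5-[(tert-butyldimethylsilyl)oxy]pentyl]-4-[(tert-butyldimethylsilyl)oxy]-3-oxopentanoate (C2 epimers) | C=CCOC(=O)C(C(=O)[C@H](C)O[Si](C)(C)C(C)(C)C)CC[C@](C)(Cl)[C@@H](Br)CO[Si](C)(C)C(C)(C)C
F6 | step 7 | prop-2-en-1-yl (4S)-2-[(3S,4S)-4-bromo-3-chloro-5-hydroxy-3-methylpentyl]-4-[(tert-butyldimethylsilyl)oxy]-3-oxopentanoate (C2 epimers) | C=CCOC(=O)C(C(=O)[C@H](C)O[Si](C)(C)C(C)(C)C)CC[C@](C)(Cl)[C@@H](Br)CO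
F7 | step 7 | prop-2-en-1-yl (4S)-2-[(3S,4S)-4-bromo-3-chloro-5-[(methanesulfonyl)oxy]-3-methylpentyl]-4-[(tert-butyldimethylsilyl)oxy]-3-oxopentanoate (C2 epimers) | C=CCOC(=O)C(C(=O)[C@H](C)O[Si](C)(C)C(C)(C)C)CC[C@](C)(Cl)[C@@H](Br)COS(C)(=O)=O
F8 | step 8 | trimethylsilyl (3S,4S)-3-bromo-1-[(2S)-2-[(tert-butyldimethylsilyl)oxy]propanoyl]-4-chloro-4-methylcyclohexane-1-carboxylate (C1 epimers) | C[Si](C)(C)OC(=O)C1(C(=O)[C@H](C)O[Si](C)(C)C(C)(C)C)CC[C@](C)(Cl)[C@@H](Br)C1
F9 | step 8 | tert-butyl({(2S)-1-[(3S,4S)-3-bromo-4-chloro-4-methylcyclohexylidene]-1-[(trimethylsilyl)oxy]propan-2-yl}oxy)dimethylsilane | C[C@H](O[Si](C)(C)C(C)(C)C)C(O[Si](C)(C)C)=C1CC[C@](C)(Cl)[C@@H](Br)C1
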